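**Retrosynthetic overview**

- The route rests on one feature: the C1 carboxyl carbon of ring A and the C6' formyl carbon of ring B both sit ortho to the diaryl ether oxygen (C6–O–C1'). Bonded to each other they form ring C, a seven-membered dibenzo[b,f]oxepin-10(11H)-one.
- Endgame: ring C is cut at C10–C11 by enolate hydroxylation and periodate cleavage of the ketol (ketone carbon to acid, carbinol carbon to aldehyde), then the MOM and silyl ethers are removed.
- Ring C is the only ring made; it is closed by palladium-catalysed intramolecular alpha-arylation of the C1 acetyl enolate with the C6' bromide. Rings A and B are bought as arenes.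
- The diaryl ether comes from SNAr on 3-acetyl-4-fluoro-2-methoxybenzaldehyde; the formyl group then gives the (S)-carbinol by catalytic asymmetric methallylation and hydrogenation.
- The fluoro keto aldehyde comes from lithiation and acetylation between F and OMe of the acetal of 4-fluoro-2-methoxybenzaldehyde; the bromophenol comes from 2-hydroxy-4-methylbenzaldehyde.

Key step: step 10

Remark: the fluoride is displaced while the formyl group is still para to it, since an acetyl group twisted between two ortho substituents would activate poorly alone; the C11 carbinol of ketol 20 is carried as both epimers because step 12 destroys it.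

**Step 1**
Reactants: 1 4-fluoro-2-methoxybenzaldehyde
Product: 2 1-(dimethoxymethyl)-4-fluoro-2-methoxybenzene
Conditions: HC(OMe)3, TsOH·H2O (cat.), MeOH, rt
Reagents that add atoms: trimethyl orthoformate, COC(OC)OC; methanol, CO
Why: Acid-catalysed acetalisation with an orthoformate as water scavenger should mask the aldehyde against the organolithium base of step 2.

**Step 2**
Reactants: 2 1-(dimethoxymethyl)-4-fluoro-2-methoxybenzene; 3 N-methoxy-N-methylacetamide
Product: 6 3-acetyl-4-fluoro-2-methoxybenzaldehyde, via aryllithium 4 (not isolated), via keto acetal 5 (not isolated)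
Conditions: n-BuLi, THF, −78 °C; then 3, −78 °C; then 2 M aq. HCl, THF, rt
Reagents that add atoms: water, O
Why: Directed ortho-lithiation should take place at the ring C–H flanked by fluorine and methoxy (the most acidic site), the aryllithium acylates the Weinreb amide through a chelated adduct that cannot over-add, and the aqueous acid work-up releases the ketone and hydrolyses the dimethyl acetal.

**Step 3**
Reactants: 7 2-hydroxy-4-methylbenzaldehyde
Product: 8 2-(methoxymethoxy)-4-methylbenzaldehyde
Conditions: MOMCl, i-Pr2NEt, CH2Cl2, 0 °C → rt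
Reagents that add atoms: chloromethyl methyl ether, COCCl
Why: O-alkylation of the only hydroxyl group (MOM protection) fixes which oxygen of the later catechol carries the protecting group.

**Step 4**
Reactants: 8 2-(methoxymethoxy)-4-methylbenzaldehyde
Product: 10 2-(methoxymethoxy)-4-methylphenol, via aryl formate 9 (not isolated)
Conditions: mCPBA, CH2Cl2, 0 °C → rt; then K2CO3 (cat.), MeOH, rt
Reagents that add atoms: mCPBA, OOC(=O)c1cccc(Cl)c1
Why: Baeyer–Villiger (Dakin-type) oxidation of an ortho-alkoxy benzaldehyde proceeds by migration of the electron-rich aryl group to the aryl formate, which is methanolysed to the phenol.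

**Step 5**
Reactants: 10 2-(methoxymethoxy)-4-methylphenol
Product: 11 2-bromo-6-(methoxymethoxy)-4-methylphenol
Conditions: NBS, i-Pr2NH (10 mol%), CH2Cl2, −20 → 0 °C
Reagents that add atoms: N-bromosuccinimide, O=C1CCC(=O)N1Br
Why: Amine-mediated electrophilic bromination is directed by the free phenol to its only open ortho position (para is blocked by methyl), and the non-acidic medium should leave the MOM ether intact.

**Step 6**
Reactants: 6 3-acetyl-4-fluoro-2-methoxybenzaldehyde; 11 2-bromo-6-(methoxymethoxy)-4-methylphenol
Product: 12 3-acetyl-4-[2-bromo-6-(methoxymethoxy)-4-methylphenoxy]-2-methoxybenzaldehyde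
Conditions: K2CO3, DMF, 60 °C
Reagents that add atoms: none
Why: Nucleophilic aromatic substitution (addition–elimination) should be easy because the fluoride is para to the formyl group and ortho to the acetyl group, so both carbonyls stabilise the Meisenheimer adduct formed by the hindered phenoxide.

**Step 7**
Reactants: 12 3-acetyl-4-[2-bromo-6-(methoxymethoxy)-4-methylphenoxy]-2-methoxybenzaldehyde; 13 2-methylallyl pinacol boronate
Product: 15 1-{6-[2-bromo-6-(methoxymethoxy)-4-methylphenoxy]-3-[(1S)-1-hydroxy-3-methylbut-3-en-1-yl]-2-methoxyphenyl}ethan-1-one, via pinacol borate ester 14 (not isolated)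
Conditions: (S)-TRIP [(S)-3,3'-bis(2,4,6-triisopropylphenyl)-1,1'-binaphthyl-2,2'-diyl hydrogen phosphate] (5 mol%), 4 Å MS, toluene, −30 °C; aqueous work-up
Reagents that add atoms: none
Why: Chiral phosphoric acid-catalysed allylboration runs through a closed chair transition state in which the catalyst binds the boronate oxygen and the formyl hydrogen. The (S) catalyst, mirror image of the one that pairs with Re-face attack on aryl aldehydes, is expected to deliver the methallyl group to the Si face and so set the (S)-carbinol (to be confirmed by Mosher ester analysis). The hindered methyl ketone should not react.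

**Step 8**
Reactants: 15 the (S)-homoallylic alcohol
Product: 16 1-{6-[2-bromo-6-(methoxymethoxy)-4-methylphenoxy]-3-[(1S)-1-hydroxy-3-methylbutyl]-2-methoxyphenyl}ethan-1-one
Conditions: H2 (3 atm), RhCl(PPh3)3 (5 mol%), benzene/EtOH, rt
Reagents that add atoms: none
Why: Homogeneous hydrogenation with Wilkinson's catalyst saturates the 1,1-disubstituted alkene while leaving the aryl bromide, the ketone and the benzylic C–O bond untouched, which a heterogeneous palladium catalyst would not guarantee.

**Step 9**
Reactants: 16 the saturated (S)-alcohol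
Product: 17 1-{6-[2-bromo-6-(methoxymethoxy)-4-methylphenoxy]-2-methoxy-3-[(1S)-3-methyl-1-(triisopropylsilyloxy)butyl]phenyl}ethan-1-one
Conditions: TIPSOTf, 2,6-lutidine, CH2Cl2, −78 → 0 °C
Reagents that add atoms: triisopropylsilyl triflate, CC(C)[Si](OS(=O)(=O)C(F)(F)F)(C(C)C)C(C)C
Why: Silylation of the secondary alcohol with a silyl triflate is fast at low temperature, while 2,6-lutidine is too weak a base to turn the hindered methyl ketone into its enol silane.

**Step 10**
Reactants: 17 the bromo diaryl ether methyl ketone
Product: 18 9-methoxy-4-(methoxymethoxy)-2-methyl-8-[(1S)-3-methyl-1-(triisopropylsilyloxy)butyl]dibenzo[b,f]oxepin-10(11H)-one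
Conditions: Pd2(dba)3 (2.5 mol%), XPhos (6 mol%), NaOtBu (2.2 equiv), degassed toluene (0.02 M), 80 °C
Reagents that add atoms: none
Why: Zerovalent palladium inserts into the C6'–Br bond of ring B to give an aryl bromide complex of divalent palladium, the sodium enolate of the C1 acetyl group replaces bromide on the metal, and reductive elimination forms the C6'–CH2 bond. The closest known reaction type is the Buchwald–Hartwig–Miura alpha-arylation of ketones in its intramolecular form, for which seven-membered closures are known though less common than five- or six-membered ones. Ring C closes by C–C reductive elimination from an eight-membered C,C-palladacycle, which joins the enolate carbon to C6' and gives the seven-membered oxepinone fused to both arenes. No stereocentre is formed, and the silyl-protected benzylic centre has no acidic hydrogen under these conditions. The step needs chemoselectivity for ring closure over intermolecular arylation and hydrodebromination; this is secured by the single enolisable site, by the ether oxygen holding enolate and arylpalladium on neighbouring ortho positions, and by moderate dilution. The more acidic C11 methylene of the product rests as its enolate and has no bromide left to react with.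

**Step 11**
Reactants: 18 the dibenzo[b,f]oxepin-10(11H)-one
Product: 20 11-hydroxy-9-methoxy-4-(methoxymethoxy)-2-methyl-8-[(1S)-3-methyl-1-(triisopropylsilyloxy)butyl]dibenzo[b,f]oxepin-10(11H)-one (both C11 epimers), via potassium enolate 19 (not isolated)
Conditions: KN(SiMe3)2, THF, −78 °C; 2-(phenylsulfonyl)-3-phenyloxaziridine, −78 °C; AcOH, −78 °C
Reagents that add atoms: 2-(phenylsulfonyl)-3-phenyloxaziridine, O=S(=O)(c1ccccc1)N1OC1c1ccccc1
Why: Davis oxaziridine hydroxylation of the only possible enolate transfers oxygen to C11; the new centre is not controlled and need not be, and the cold acidic quench is meant to prevent transposition of the ketol through its enediolate.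

**Step 12**
Reactants: 20 the C11 ketol
Product: 21 6-[2-formyl-6-(methoxymethoxy)-4-methylphenoxy]-2-methoxy-3-[(1S)-3-methyl-1-(triisopropylsilyloxy)butyl]benzoic acid
Conditions: NaIO4, THF/H2O (2:1), rt
Reagents that add atoms: water, O; sodium periodate, [Na+].[O-]I(=O)(=O)=O
Why: Malaprade-type periodate cleavage of the alpha-ketol through the cyclic periodate ester of the ketone hydrate turns the C10 ketone carbon into the C1 carboxylic acid and the C11 carbinol carbon into the C6' aldehyde, so both oxidation levels arise at once.

**Step 13**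
Reactants: 21 the MOM-protected acid aldehyde
Product: 22 6-(2-formyl-6-hydroxy-4-methylphenoxy)-2-methoxy-3-[(1S)-3-methyl-1-(triisopropylsilyloxy)butyl]benzoic acid
Conditions: 3 M aq. HCl, THF, 40 °C
Reagents that add atoms: none
Why: Acid-catalysed hydrolysis of the phenolic MOM acetal should be faster than cleavage of the bulky triisopropylsilyl ether, which keeps the benzylic oxygen from ionising; any silyl ether lost early only anticipates step 14.

**Step 14**
Reactants: 22 the silyl-protected phenol
Product: 23 tenellic acid B [6-(2-formyl-6-hydroxy-4-methylphenoxy)-3-[(1S)-1-hydroxy-3-methylbutyl]-2-methoxybenzoic acid]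
Conditions: HF·pyridine, pyridine, THF, 0 °C → rt
Reagents that add atoms: none
Why: Fluoride-mediated desilylation breaks the O–Si bond and not the benzylic C–O bond, so the (S) centre is kept, and the buffered medium leaves aldehyde, phenol and acid alone.

**Compound list**

1 | 4-fluoro-2-methoxybenzaldehyde | COc1cc(F)ccc1C=O | starting material
2 | 1-(dimethoxymethyl)-4-fluoro-2-methoxybenzene | COc1cc(F)ccc1C(OC)OC | intermediate
3 | N-methoxy-N-methylacetamide | CC(=O)N(C)OC | starting material
4 | [3-(dimethoxymethyl)-6-fluoro-2-methoxyphenyl]lithium | COc1c([Li])c(F)ccc1C(OC)OC | intermediate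
5 | 1-[3-(dimethoxymethyl)-6-fluoro-2-methoxyphenyl]ethan-1-one | COc1c(C(C)=O)c(F)ccc1C(OC)OC | intermediate
6 | 3-acetyl-4-fluoro-2-methoxybenzaldehyde | COc1c(C(C)=O)c(F)ccc1C=O | intermediate
7 | 2-hydroxy-4-methylbenzaldehyde | Cc1ccc(C=O)c(O)c1 | starting material
8 | 2-(methoxymethoxy)-4-methylbenzaldehyde | COCOc1cc(C)ccc1C=O | intermediate
9 | 2-(methoxymethoxy)-4-methylphenyl formate | COCOc1cc(C)ccc1OC=O | intermediate
10 | 2-(methoxymethoxy)-4-methylphenol | COCOc1cc(C)ccc1O | intermediate
11 | 2-bromo-6-(methoxymethoxy)-4-methylphenol | COCOc1cc(C)cc(Br)c1O | intermediate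
12 | 3-acetyl-4-[2-bromo-6-(methoxymethoxy)-4-methylphenoxy]-2-methoxybenzaldehyde | COc1c(C=O)ccc(Oc2c(OCOC)cc(C)cc2Br)c1C(C)=O | intermediate
13 | 2-methylallyl pinacol boronate [4,4,5,5-tetramethyl-2-(2-methylallyl)-1,3,2-dioxaborolane] | CC(=C)CB1OC(C)(C)C(C)(C)O1 | starting material
14 | pinacol borate ester of 15 | COc1c([C@@H](OB2OC(C)(C)C(C)(C)O2)CC(C)=C)ccc(Oc2c(OCOC)cc(C)cc2Br)c1C(C)=O | intermediate
15 | 1-{6-[2-bromo-6-(methoxymethoxy)-4-methylphenoxy]-3-[(1S)-1-hydroxy-3-methylbut-3-en-1-yl]-2-methoxyphenyl}ethan-1-one | COc1c([C@@H](O)CC(C)=C)ccc(Oc2c(OCOC)cc(C)cc2Br)c1C(C)=O | intermediate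
16 | 1-{6-[2-bromo-6-(methoxymethoxy)-4-methylphenoxy]-3-[(1S)-1-hydroxy-3-methylbutyl]-2-methoxyphenyl}ethan-1-one | COc1c([C@@H](O)CC(C)C)ccc(Oc2c(OCOC)cc(C)cc2Br)c1C(C)=O | intermediate
17 | 1-{6-[2-bromo-6-(methoxymethoxy)-4-methylphenoxy]-2-methoxy-3-[(1S)-3-methyl-1-(triisopropylsilyloxy)butyl]phenyl}ethan-1-one | COc1c([C@@H](O[Si](C(C)C)(C(C)C)C(C)C)CC(C)C)ccc(Oc2c(OCOC)cc(C)cc2Br)c1C(C)=O | intermediate
18 | 9-methoxy-4-(methoxymethoxy)-2-methyl-8-[(1S)-3-methyl-1-(triisopropylsilyloxy)butyl]dibenzo[b,f]oxepin-10(11H)-one | COc1c([C@@H](O[Si](C(C)C)(C(C)C)C(C)C)CC(C)C)ccc2Oc3c(OCOC)cc(C)cc3CC(=O)c12 | intermediate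
19 | potassium enolate of 18 (C10 enolate) | COc1c([C@@H](O[Si](C(C)C)(C(C)C)C(C)C)CC(C)C)ccc2Oc3c(OCOC)cc(C)cc3C=C(O[K])c12 | intermediate
20 | 11-hydroxy-9-methoxy-4-(methoxymethoxy)-2-methyl-8-[(1S)-3-methyl-1-(triisopropylsilyloxy)butyl]dibenzo[b,f]oxepin-10(11H)-one, both C11 epimers | COc1c([C@@H](O[Si](C(C)C)(C(C)C)C(C)C)CC(C)C)ccc2Oc3c(OCOC)cc(C)cc3C(O)C(=O)c12 | intermediate
21 | 6-[2-formyl-6-(methoxymethoxy)-4-methylphenoxy]-2-methoxy-3-[(1S)-3-methyl-1-(triisopropylsilyloxy)butyl]benzoic acid | COc1c([C@@H](O[Si](C(C)C)(C(C)C)C(C)C)CC(C)C)ccc(Oc2c(OCOC)cc(C)cc2C=O)c1C(=O)O | intermediate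
22 | 6-(2-formyl-6-hydroxy-4-methylphenoxy)-2-methoxy-3-[(1S)-3-methyl-1-(triisopropylsilyloxy)butyl]benzoic acid | COc1c([C@@H](O[Si](C(C)C)(C(C)C)C(C)C)CC(C)C)ccc(Oc2c(O)cc(C)cc2C=O)c1C(=O)O | intermediate
23 | tenellic acid B, 6-(2-formyl-6-hydroxy-4-methylphenoxy)-3-[(1S)-1-hydroxy-3-methylbutyl]-2-methoxybenzoic acid | COc1c([C@@H](O)CC(C)C)ccc(Oc2c(O)cc(C)cc2C=O)c1C(=O)O | target

**Step count**

Total: 14 steps. Longest linear sequence: 12 steps (steps 3–14, from 2-hydroxy-4-methylbenzaldehyde); the ring A branch from 4-fluoro-2-methoxybenzaldehyde is 11 steps.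

**Steps most likely to fail**

1. Step 10. Ring closure through the eight-membered palladacycle may be too slow, so that hydrodebromination of ring B, intermolecular arylation or base-driven self-condensation of the sodium enolate takes over. The fallback sets out from 17 and replaces the alkali enolate by a preformed enol silane coupled under neutral conditions. TMSOTf and Et3N in CH2Cl2 at 0 °C should give the trimethylsilyl enol ether of 17, F1. Bu3SnF with Pd(OAc)2 and P(t-Bu)3 in toluene at 85 °C should then form the tin enolate in the flask and couple it with the C6' bromide (palladium-catalysed arylation of enol silanes). This comes back to the route at 18.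

2. Step 11. In the basic medium the ketol may transpose through its enediolate, which would exchange the rings that receive acid and aldehyde, or be oxidised further to the 1,2-diketone. The fallback sets out from 18 and avoids the ketol. TMSOTf and Et3N in CH2Cl2 should give the 10-trimethylsilyloxy dibenzo[b,f]oxepine, F2. Ozonolysis (O3, CH2Cl2, −78 °C, then Me2S) cleaves the C10=C11 enol ether bond to the trimethylsilyl ester of the acid aldehyde, F3, which hydrolyses on aqueous work-up. This comes back to the route at 21 and bypasses 20 and step 12.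

3. Step 6. Under carbonate at elevated temperature, aldol-type condensation between the acetyl group of one molecule and the formyl group of another may compete with the attack of the doubly ortho-substituted phenoxide. The fallback sets out from 2 and carries the two-carbon unit as a non-enolisable carbinol. Lithiation as in step 2 (via 4) and quenching with acetaldehyde should give 1-[3-(dimethoxymethyl)-6-fluoro-2-methoxyphenyl]ethan-1-ol, F4. Aqueous HCl releases 4-fluoro-3-(1-hydroxyethyl)-2-methoxybenzaldehyde, F5. SNAr with 11 (K2CO3, DMF, 90 °C, activation by the para formyl group) gives the diaryl ether carbinol 4-[2-bromo-6-(methoxymethoxy)-4-methylphenoxy]-3-(1-hydroxyethyl)-2-methoxybenzaldehyde, F6. Dess–Martin oxidation of the secondary alcohol then comes back to the route at 12.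

**Further compounds**

F1 | step 10 | trimethylsilyl enol ether of 17, {1-[6-(2-bromo-6-(methoxymethoxy)-4-methylphenoxy)-2-methoxy-3-((1S)-3-methyl-1-(triisopropylsilyloxy)butyl)phenyl]ethenyloxy}trimethylsilane | COc1c([C@@H](O[Si](C(C)C)(C(C)C)C(C)C)CC(C)C)ccc(Oc2c(OCOC)cc(C)cc2Br)c1C(=C)O[Si](C)(C)C
F2 | step 11 | 9-methoxy-4-(methoxymethoxy)-2-methyl-8-[(1S)-3-methyl-1-(triisopropylsilyloxy)butyl]-10-(trimethylsilyloxy)dibenzo[b,f]oxepine | COc1c([C@@H](O[Si](C(C)C)(C(C)C)C(C)C)CC(C)C)ccc2Oc3c(OCOC)cc(C)cc3C=C(O[Si](C)(C)C)c12
F3 | step 11 | trimethylsilyl 6-[2-formyl-6-(methoxymethoxy)-4-methylphenoxy]-2-methoxy-3-[(1S)-3-methyl-1-(triisopropylsilyloxy)butyl]benzoate | COc1c([C@@H](O[Si](C(C)C)(C(C)C)C(C)C)CC(C)C)ccc(Oc2c(OCOC)cc(C)cc2C=O)c1C(=O)O[Si](C)(C)C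
F4 | step 6 | 1-[3-(dimethoxymethyl)-6-fluoro-2-methoxyphenyl]ethan-1-ol (racemic) | COc1c(C(C)O)c(F)ccc1C(OC)OC
F5 | step 6 | 4-fluoro-3-(1-hydroxyethyl)-2-methoxybenzaldehyde (racemic) | COc1c(C(C)O)c(F)ccc1C=O
F6 | step 6 | 4-[2-bromo-6-(methoxymethoxy)-4-methylphenoxy]-3-(1-hydroxyethyl)-2-methoxybenzaldehyde (racemic) | COc1c(C=O)ccc(Oc2c(OCOC)cc(C)cc2Br)c1C(C)O
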